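TBS = tert-butyldimethylsilyl. (S,S)-iPr-BOX = 2,2'-(propane-2,2-diyl)bis[(4S)-4-isopropyl-4,5-dihydrooxazole].

## Retrosynthetic overview
1. The stilbene C=C is made last. An E-selective Horner–Wadsworth–Emmons reaction joins a 2,3-diaryl-1,4-benzodioxine-6-carbaldehyde to a 3,5-disiloxybenzyl phosphonate, and fluoride then removes all six silyl groups.
2. The dioxane is the only ring formed. Its C3–O bond is closed by acid (SN1) from a 2-aryloxy-1,2-diarylethanol that carries an ortho phenol, and the trans geometry is relayed from C2 under thermodynamic control.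
3. The key C2–C3 bond comes from an α-aryloxybenzyl carbanion (a ligand-bound organolithium made from an aryl benzyl ether) and 3,4-disiloxybenzaldehyde. Both carbons have aldehyde-type polarity, and this step sets C2 as R with the aryl ether already in place.
4. The aryl benzyl ether comes from 4-O-selective benzylation of 3,4-dihydroxybenzaldehyde with 3,5-disiloxybenzyl bromide. The same bromide also gives the phosphonate.
5. The starting materials are 3,5-dihydroxybenzyl alcohol and 3,4-dihydroxybenzaldehyde, the latter used twice.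

Assumption: the (S,S)-ligand is taken to give the (2R) adduct; the sense of induction on this new substrate must be confirmed on the first run (rotation/CD of 14), and the equally available (R,R)-ligand is used if it is opposite.

## Route

Step 1
Reactants: 1 3,5-dihydroxybenzyl alcohol
Product: 2 3,5-bis(TBSO)benzyl TBS ether
Conditions: TBSCl (3.5 equiv), imidazole (7 equiv), DMF, rt
Reagents that add atoms: tert-butyldimethylsilyl chloride, CC(C)(C)[Si](C)(C)Cl
Why: Exhaustive imidazole-promoted silyl ether formation caps all three hydroxyls cleanly, and the sp3 benzylic ether is singled out in the next step; no stereocentre is involved.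

Step 2
Reactants: 2 3,5-bis(TBSO)benzyl TBS ether
Product: 3 3,5-bis(TBSO)benzyl bromide
Conditions: Ph3PBr2 (1.15 equiv, commercial), CH2Cl2, 0 °C to rt
Reagents that add atoms: dibromotriphenylphosphorane, BrP(Br)(c1ccccc1)(c1ccccc1)c1ccccc1
Why: This is an Appel-type bromodesilylation in which only the benzylic O–Si ether can form an oxyphosphonium ion that bromide displaces by SN2, while aryl silyl ethers have no displaceable carbon and survive.

Step 3
Reactants: 3 3,5-bis(TBSO)benzyl bromide; 4 3,4-dihydroxybenzaldehyde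
Product: 5 4-{[3,5-bis(TBSO)benzyl]oxy}-3-hydroxybenzaldehyde
Conditions: NaHCO3 (1.5 equiv), NaI (0.3 equiv), DMF, 40 °C
Reagents that add atoms: none
Why: In this Williamson etherification under weak-base control, only the 4-OH (para to CHO, pKa about 7.5) is ionised by bicarbonate, so the oxygen para to the future styryl carbon is placed on the resorcinol-bearing carbon, as the target requires.

Step 4
Reactants: 5 4-{[3,5-bis(TBSO)benzyl]oxy}-3-hydroxybenzaldehyde
Product: 6 2-{[3,5-bis(TBSO)benzyl]oxy}-5-(dimethoxymethyl)phenol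
Conditions: HC(OMe)3 (3 equiv), CSA (2 mol %), MeOH, rt; Et3N quench, Et3N-deactivated silica
Reagents that add atoms: trimethyl orthoformate, COC(OC)OC
Why: Acid-catalysed acetalisation with the orthoester as water scavenger masks the aldehyde against t-BuLi, and the aryl silyl ethers and the phenol tolerate trace acid.

Step 5
Reactants: 4 3,4-dihydroxybenzaldehyde
Product: 7 3,4-bis(TBSO)benzaldehyde
Conditions: TBSCl (2.4 equiv), imidazole (5 equiv), DMF, rt
Reagents that add atoms: tert-butyldimethylsilyl chloride, CC(C)(C)[Si](C)(C)Cl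
Why: Standard phenol silylation gives a non-enolisable aldehyde electrophile that carries no directing or acidic groups.

Step 6
Reactants: 6 2-{[3,5-bis(TBSO)benzyl]oxy}-5-(dimethoxymethyl)phenol; 7 3,4-bis(TBSO)benzaldehyde
Product: 9 (2R)-1-[3,4-bis(TBSO)phenyl]-2-[3,5-bis(TBSO)phenyl]-2-[4-(dimethoxymethyl)-2-hydroxyphenoxy]ethan-1-ol (C-1 epimer mixture), via dilithiated ether 8 (not isolated)
Conditions: t-BuLi (2.1 equiv), (S,S)-iPr-BOX (2.2 equiv, recovered), Et2O/hexane, −78 °C, 1 h; then 7 (1.2 equiv), −78 °C; AcOH quench at −78 °C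
Reagents that add atoms: tert-butyllithium, [Li]C(C)(C)C (supplies the lithium of 8 only; none of its atoms stay in 9)
Why: Proposed new method: the first t-BuLi forms the lithium phenoxide, which makes the aryloxy ring too electron-rich for ipso attack (suppressing the [1,2]-Wittig shift and ring lithiation), the second removes an OCH2 proton to give the α-aryloxybenzyllithium 8, an α-oxygenated carbanion that attacks the aldehyde carbon of 7 so that two carbons of aldehyde-type polarity are joined; the configurationally labile C–Li centre equilibrates inside the chiral bis(oxazoline)·Li complex (dynamic resolution) and trapping of the favoured complex sets C-2 as R, while C-1 forms as an epimer mixture that step 7 corrects; the closest known reaction types are α-lithiation/carbonyl trapping of aryl benzyl ethers with t-BuLi at −78 °C and bis(oxazoline)/t-BuLi enantioselective lithiation–substitution of benzyl alkyl ethers and O-benzyl carbamates.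

Step 7
Reactants: 9 (2R)-1-[3,4-bis(TBSO)phenyl]-2-[3,5-bis(TBSO)phenyl]-2-[4-(dimethoxymethyl)-2-hydroxyphenoxy]ethan-1-ol (C-1 epimer mixture)
Product: 10 (2R,3R)-3-[3,4-bis(TBSO)phenyl]-2-[3,5-bis(TBSO)phenyl]-2,3-dihydro-1,4-benzodioxine-6-carbaldehyde (trans)
Conditions: TFA (10 equiv), water-saturated CH2Cl2 (0.01 M), 0 °C to rt; NaHCO3 work-up
Reagents that add atoms: water, O
Why: In this SN1 cyclodehydration TFA ionises only the 4-siloxy-stabilised benzylic alcohol (a p-quinone-methide-like cation), the neighbouring phenol closes the six-membered ring, reversible C3–O ionisation funnels both C-1 epimers into the diequatorial trans (3R) product, the meta-oxygenated benzylic C-2 cannot ionise and keeps its R configuration, and the acetal is hydrolysed in the same pot, which also deactivates the benzo ring towards Friedel–Crafts closure.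

Step 8
Reactants: 3 3,5-bis(TBSO)benzyl bromide
Product: 11 diethyl [3,5-bis(TBSO)benzyl]phosphonate
Conditions: P(OEt)3 (neat, 3 equiv), 130 °C; excess removed in vacuo
Reagents that add atoms: triethyl phosphite, CCOP(OCC)OCC
Why: The Michaelis–Arbuzov reaction of a reactive benzylic bromide runs under neutral thermal conditions that leave aryl silyl ethers intact.

Step 9
Reactants: 10 (2R,3R)-3-[3,4-bis(TBSO)phenyl]-2-[3,5-bis(TBSO)phenyl]-2,3-dihydro-1,4-benzodioxine-6-carbaldehyde; 11 diethyl [3,5-bis(TBSO)benzyl]phosphonate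
Product: 14 cassigarol E, via lithiated phosphonate 12 (not isolated), via hexa-TBS cassigarol E 13 (not isolated)
Conditions: 11 (1.2 equiv), n-BuLi (1.2 equiv), THF, −78 °C; 10, −78 °C to rt; then Et3N·3HF (excess), rt, argon; pH 5 work-up, Sephadex LH-20
Reagents that add atoms: n-butyllithium, [Li]CCCC (supplies the lithium of 12 only; none of its atoms stay in 14)
Why: The Horner–Wadsworth–Emmons olefination of an aryl aldehyde with a semi-stabilised benzyl phosphonate anion gives the E-alkene under thermodynamic control without touching the non-acidic C-2/C-3 hydrogens, and mildly acidic fluoride then cleaves all six aryl Si–O bonds without oxidising the catechol or opening the dioxane.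

## Compound list
1 | 3,5-dihydroxybenzyl alcohol | OCc1cc(O)cc(O)c1 | starting material
2 | 3,5-bis(TBSO)benzyl TBS ether | CC(C)(C)[Si](C)(C)OCc1cc(O[Si](C)(C)C(C)(C)C)cc(O[Si](C)(C)C(C)(C)C)c1 | intermediate
3 | 3,5-bis(TBSO)benzyl bromide | BrCc1cc(O[Si](C)(C)C(C)(C)C)cc(O[Si](C)(C)C(C)(C)C)c1 | intermediate
4 | 3,4-dihydroxybenzaldehyde | O=Cc1ccc(O)c(O)c1 | starting material
5 | 4-{[3,5-bis(TBSO)benzyl]oxy}-3-hydroxybenzaldehyde | O=Cc1ccc(OCc2cc(O[Si](C)(C)C(C)(C)C)cc(O[Si](C)(C)C(C)(C)C)c2)c(O)c1 | intermediate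
6 | 2-{[3,5-bis(TBSO)benzyl]oxy}-5-(dimethoxymethyl)phenol | COC(OC)c1ccc(OCc2cc(O[Si](C)(C)C(C)(C)C)cc(O[Si](C)(C)C(C)(C)C)c2)c(O)c1 | intermediate
7 | 3,4-bis(TBSO)benzaldehyde | O=Cc1ccc(O[Si](C)(C)C(C)(C)C)c(O[Si](C)(C)C(C)(C)C)c1 | intermediate
8 | dilithiated ether (lithium phenoxide / α-aryloxybenzyllithium, BOX-bound, C–Li centre configurationally labile) | COC(OC)c1ccc(OC([Li])c2cc(O[Si](C)(C)C(C)(C)C)cc(O[Si](C)(C)C(C)(C)C)c2)c(O[Li])c1 | intermediate (not isolated)
9 | (2R)-1-[3,4-bis(TBSO)phenyl]-2-[3,5-bis(TBSO)phenyl]-2-[4-(dimethoxymethyl)-2-hydroxyphenoxy]ethan-1-ol, C-1 epimer mixture | OC(c1ccc(O[Si](C)(C)C(C)(C)C)c(O[Si](C)(C)C(C)(C)C)c1)[C@@H](c1cc(O[Si](C)(C)C(C)(C)C)cc(O[Si](C)(C)C(C)(C)C)c1)Oc1ccc(C(OC)OC)cc1O | intermediate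
10 | (2R,3R)-3-[3,4-bis(TBSO)phenyl]-2-[3,5-bis(TBSO)phenyl]-2,3-dihydro-1,4-benzodioxine-6-carbaldehyde | O=Cc1ccc2c(c1)O[C@H](c1ccc(O[Si](C)(C)C(C)(C)C)c(O[Si](C)(C)C(C)(C)C)c1)[C@@H](c1cc(O[Si](C)(C)C(C)(C)C)cc(O[Si](C)(C)C(C)(C)C)c1)O2 | intermediate
11 | diethyl [3,5-bis(TBSO)benzyl]phosphonate | CCOP(=O)(Cc1cc(O[Si](C)(C)C(C)(C)C)cc(O[Si](C)(C)C(C)(C)C)c1)OCC | intermediate
12 | lithiated phosphonate | CCOP(=O)(OCC)C([Li])c1cc(O[Si](C)(C)C(C)(C)C)cc(O[Si](C)(C)C(C)(C)C)c1 | intermediate (not isolated)
13 | hexa-TBS cassigarol E | CC(C)(C)[Si](C)(C)Oc1cc(O[Si](C)(C)C(C)(C)C)cc(/C=C/c2ccc3c(c2)O[C@H](c2ccc(O[Si](C)(C)C(C)(C)C)c(O[Si](C)(C)C(C)(C)C)c2)[C@@H](c2cc(O[Si](C)(C)C(C)(C)C)cc(O[Si](C)(C)C(C)(C)C)c2)O3)c1 | intermediate (not isolated)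
14 | cassigarol E, 5-[(E)-2-[(2R,3R)-3-(3,4-dihydroxyphenyl)-2-(3,5-dihydroxyphenyl)-2,3-dihydro-1,4-benzodioxin-6-yl]ethenyl]benzene-1,3-diol | Oc1cc(O)cc(/C=C/c2ccc3c(c2)O[C@H](c2ccc(O)c(O)c2)[C@@H](c2cc(O)cc(O)c2)O3)c1 | target

## Step count
- Total step count: 9.
- Longest linear sequence: 7 (steps 1, 2, 3, 4, 6, 7, 9).

## Steps most likely to fail

**Step 6 (highest risk).**
- The level and sense of induction are untested for an aryl benzyl ether that carries a neighbouring lithium phenoxide.
- A [1,2]-Wittig shift or ring lithiation could also compete.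
- The fallback sets out from 6 and 7 and moves enantiocontrol from the C–C bond formation to a later reduction.
- The lithiation/addition is run without ligand (t-BuLi, THF, −78 °C) to give the racemic adduct F1.
- MnO2 in CH2Cl2 oxidises the benzylic alcohol to the α-aryloxy ketone F2, whose C-2 hydrogen is acidic enough to racemise in amine base.
- Noyori–Ikariya transfer hydrogenation under dynamic kinetic resolution then delivers a single C-1 epimer with 2R configuration. The conditions are RuCl(p-cymene)(TsDPEN), amine-rich HCO2H/Et3N, 40 °C, with the catalyst enantiomer chosen for 2R.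
- That product is one of the two components of 9, so the route is rejoined at 9.

**Step 7.**
- The cation may lose the para silyl group.
- It may undergo a 1,2-hydride shift to a deoxybenzoin.
- On long exposure it may close on carbon to give a 2,3-diaryl-dihydrobenzofuran.
- The fallback sets out from 9 and replaces the acid SN1 closure with a fluoride-triggered quinone methide closure.
- Ac2O/pyridine/DMAP gives the diacetate F3.
- TBAF·3H2O in THF at 0 °C strips the silyl groups and the aryl acetate. The 4-phenoxide then expels the benzylic acetate to form a p-quinone methide.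
- The neighbouring phenoxide closes onto the quinone methide by a reversible, trans-selective oxa-1,6-addition.
- A brief 1 M HCl work-up frees the aldehyde to give the tetraphenol aldehyde F4.
- TBSCl/imidazole in DMF re-silylates it, and the route is rejoined at 10.

**Step 9.**
- The telescoped process allows no purification at the protected stage.
- Base-induced loss of the 4-O-silyl group could open the dioxane through a quinone methide.
- The air-sensitive hexaphenol must be separated from phosphate salts.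
- The fallback sets out from 10 and replaces the carbanion olefination with a palladium coupling.
- Wittig methylenation (Ph3P=CH2, THF, 0 °C) gives the 6-vinyl dioxane F5.
- A Heck reaction (Pd(OAc)2, P(o-tol)3, Et3N, MeCN, 85 °C) with 1-bromo-3,5-bis(TBSO)benzene F6 gives the E-stilbene. F6 is made in one step from commercial 5-bromoresorcinol with TBSCl/imidazole.
- The route is rejoined at 13, which is now isolated and purified before the Et3N·3HF treatment of step 9.

## Further compounds
F1 | step 6 | racemic 1-[3,4-bis(TBSO)phenyl]-2-[3,5-bis(TBSO)phenyl]-2-[4-(dimethoxymethyl)-2-hydroxyphenoxy]ethan-1-ol | OC(c1ccc(O[Si](C)(C)C(C)(C)C)c(O[Si](C)(C)C(C)(C)C)c1)C(c1cc(O[Si](C)(C)C(C)(C)C)cc(O[Si](C)(C)C(C)(C)C)c1)Oc1ccc(C(OC)OC)cc1O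
F2 | step 6 | 1-[3,4-bis(TBSO)phenyl]-2-[3,5-bis(TBSO)phenyl]-2-[4-(dimethoxymethyl)-2-hydroxyphenoxy]ethan-1-one (racemic, C-2 labile) | O=C(c1ccc(O[Si](C)(C)C(C)(C)C)c(O[Si](C)(C)C(C)(C)C)c1)C(c1cc(O[Si](C)(C)C(C)(C)C)cc(O[Si](C)(C)C(C)(C)C)c1)Oc1ccc(C(OC)OC)cc1O
F3 | step 7 | (2R)-2-[2-acetoxy-4-(dimethoxymethyl)phenoxy]-1-[3,4-bis(TBSO)phenyl]-2-[3,5-bis(TBSO)phenyl]ethyl acetate (C-1 epimer mixture) | CC(=O)OC(c1ccc(O[Si](C)(C)C(C)(C)C)c(O[Si](C)(C)C(C)(C)C)c1)[C@@H](c1cc(O[Si](C)(C)C(C)(C)C)cc(O[Si](C)(C)C(C)(C)C)c1)Oc1ccc(C(OC)OC)cc1OC(C)=O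
F4 | step 7 | (2R,3R)-3-(3,4-dihydroxyphenyl)-2-(3,5-dihydroxyphenyl)-2,3-dihydro-1,4-benzodioxine-6-carbaldehyde | O=Cc1ccc2c(c1)O[C@H](c1ccc(O)c(O)c1)[C@@H](c1cc(O)cc(O)c1)O2
F5 | step 9 | (2R,3R)-3-[3,4-bis(TBSO)phenyl]-2-[3,5-bis(TBSO)phenyl]-6-vinyl-2,3-dihydro-1,4-benzodioxine | C=Cc1ccc2c(c1)O[C@H](c1ccc(O[Si](C)(C)C(C)(C)C)c(O[Si](C)(C)C(C)(C)C)c1)[C@@H](c1cc(O[Si](C)(C)C(C)(C)C)cc(O[Si](C)(C)C(C)(C)C)c1)O2
F6 | step 9 | 1-bromo-3,5-bis(TBSO)benzene | Brc1cc(O[Si](C)(C)C(C)(C)C)cc(O[Si](C)(C)C(C)(C)C)c1
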